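**Retrosynthetic overview** (C-numbering follows the nonadecene chain: C1–C5 pentyl, C6 ring C–O, C7 ester carbon, C8 CH2, C9 ring C–O, C10 carbinol, C18=C19 alkene)
1. Target 25 ⇐ 22 by acylation of O7 with tetradecanoyl chloride and final removal of the O10 silyl group.
2. The only ring (the oxolane) is closed late: O6 displaces a C9 mesylate (5-exo-tet, inversion) in acyclic 21.
3. 1,3-anti diol 18 ⇐ β-hydroxy ketone 17 by hydroxyl-directed reduction; O6/O7 are then tied up as an acetal so that only O9 is activated.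
4. Key C7–C8 disconnection: chelation-controlled Mukaiyama aldol between aldehyde 6 (C1–C7) and enol silane 16 (C8–C19).
5. 6 ⇐ (S)-trityl glycidyl ether + n-BuMgBr (C6 from the chiral pool); 16 ⇐ undec-10-enoyl chloride by Evans oxazolidinone enolate hydroxylation (C10).

Assumption: Grignard and amide-base solutions, the Davis oxaziridine and Dess–Martin periodinane count as purchased reagents; the acetal carbon of 19 and 20 is an inconsequential epimer mixture.

**Step 1**
Reactants: 1 (S)-trityl glycidyl ether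
Product: 2 (2S)-1-(trityloxy)heptan-2-ol
Conditions: n-BuMgBr (1.5 equiv), CuI (10 mol%), THF, −40 → 0 °C; then aq. NH4Cl
Reagents that add atoms: n-butylmagnesium bromide, CCCC[Mg]Br
Why: Copper-catalysed Grignard opening of the terminal epoxide (SN2 at the unhindered CH2) leaves the glycidyl stereocentre untouched, so C6 is taken from the chiral pool as (S).

**Step 2**
Reactants: 2 (2S)-1-(trityloxy)heptan-2-ol
Product: 4 (2S)-2-[(4-methoxybenzyl)oxy]-1-(trityloxy)heptane, via sodium alkoxide 3 (not isolated)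
Conditions: NaH, THF/DMF, 0 °C; then PMBCl, Bu4NI (cat.), rt
Reagents that add atoms: 4-methoxybenzyl chloride, COc1ccc(CCl)cc1
Why: Williamson etherification of the secondary alkoxide installs the PMB ether, which later chelates in step 11 and is transposed to an acetal in step 13.

**Step 3**
Reactants: 4 (2S)-2-[(4-methoxybenzyl)oxy]-1-(trityloxy)heptane
Product: 5 (2S)-2-[(4-methoxybenzyl)oxy]heptan-1-ol
Conditions: TsOH·H2O (10 mol%), MeOH/CH2Cl2, rt
Reagents that add atoms: none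
Why: Acid-catalysed SN1 methanolysis of the trityl ether through the trityl cation is far faster than PMB cleavage under catalytic acid.

**Step 4**
Reactants: 5 (2S)-2-[(4-methoxybenzyl)oxy]heptan-1-ol
Product: 6 (2S)-2-[(4-methoxybenzyl)oxy]heptanal
Conditions: Dess–Martin periodinane, pyridine, CH2Cl2, 0 °C → rt; used at once
Reagents that add atoms: none
Why: Dess–Martin oxidation is mild and buffered, so the α-alkoxy aldehyde forms without epimerisation or over-oxidation.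

**Step 5**
Reactants: 7 (4R)-4-benzyl-1,3-oxazolidin-2-one; 8 undec-10-enoyl chloride
Product: 9 (4R)-4-benzyl-3-(undec-10-enoyl)-1,3-oxazolidin-2-one
Conditions: Et3N, DMAP (10 mol%), CH2Cl2, 0 °C → rt
Reagents that add atoms: none
Why: DMAP-catalysed N-acylation (nucleophilic acyl substitution) attaches the Evans auxiliary to the C9–C19 acid.

**Step 6**
Reactants: 9 (4R)-4-benzyl-3-(undec-10-enoyl)-1,3-oxazolidin-2-one
Product: 11 (4R)-4-benzyl-3-[(2R)-2-hydroxyundec-10-enoyl]-1,3-oxazolidin-2-one, via sodium Z-enolate 10 (not isolated)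
Conditions: NaN(SiMe3)2, THF, −78 °C; then 2-(phenylsulfonyl)-3-phenyloxaziridine, −78 °C; AcOH quench
Reagents that add atoms: 2-(phenylsulfonyl)-3-phenyloxaziridine (Davis oxaziridine), O=S(=O)(c1ccccc1)N1OC1c1ccccc1
Why: Evans asymmetric enolate hydroxylation, in which the chelated Z-enolate is oxidised on the face opposite the benzyl group, sets C10 as (R) (typically ≥95:5 dr, minor isomer removed by chromatography).

**Step 7**
Reactants: 11 (4R)-4-benzyl-3-[(2R)-2-hydroxyundec-10-enoyl]-1,3-oxazolidin-2-one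
Product: 12 (2R)-2-hydroxy-N-methoxy-N-methylundec-10-enamide
Conditions: Me(MeO)NH·HCl, AlMe3, CH2Cl2, 0 °C → rt; then 11, −15 → 0 °C; 1 M HCl
Reagents that add atoms: N,O-dimethylhydroxylamine hydrochloride, CNOC.Cl
Why: Weinreb transamidation by the aluminium amide, assisted by the free α-hydroxyl, attacks the exocyclic carbonyl and releases the recoverable auxiliary without epimerisation.

**Step 8**
Reactants: 12 (2R)-2-hydroxy-N-methoxy-N-methylundec-10-enamide
Product: 13 (2R)-2-[(tert-butyldimethylsilyl)oxy]-N-methoxy-N-methylundec-10-enamide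
Conditions: TBSOTf, 2,6-lutidine, CH2Cl2, 0 °C
Reagents that add atoms: tert-butyldimethylsilyl triflate, CC(C)(C)[Si](C)(C)OS(=O)(=O)C(F)(F)F
Why: Silylation with the silyl triflate protects the hindered α-hydroxyl as a non-chelating TBS ether that survives every step until HF.

**Step 9**
Reactants: 13 (2R)-2-[(tert-butyldimethylsilyl)oxy]-N-methoxy-N-methylundec-10-enamide
Product: 14 (3R)-3-[(tert-butyldimethylsilyl)oxy]dodec-11-en-2-one
Conditions: MeMgBr, THF, −20 → 0 °C; then cold 1 M HCl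
Reagents that add atoms: methylmagnesium bromide, C[Mg]Br
Why: Weinreb ketone synthesis, where the Grignard adduct rests as a chelated tetrahedral intermediate and gives the methyl ketone on work-up without over-addition or loss of the α-stereocentre.

**Step 10**
Reactants: 14 (3R)-3-[(tert-butyldimethylsilyl)oxy]dodec-11-en-2-one
Product: 16 (3R)-3-[(tert-butyldimethylsilyl)oxy]-2-[(trimethylsilyl)oxy]dodeca-1,11-diene, via lithium enolate 15 (not isolated)
Conditions: LiN(iPr)2, THF, −78 °C; then Me3SiCl, −78 → 0 °C; pentane, filtration, used crude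
Reagents that add atoms: chlorotrimethylsilane, C[Si](C)(C)Cl
Why: Kinetic deprotonation at the unhindered methyl group followed by O-silylation gives the terminal enol silane and leaves C10 untouched.

**Step 11** (key fragment union)
Reactants: 6 (2S)-2-[(4-methoxybenzyl)oxy]heptanal; 16 (3R)-3-[(tert-butyldimethylsilyl)oxy]-2-[(trimethylsilyl)oxy]dodeca-1,11-diene
Product: 17 (6S,7S,10R)-10-[(tert-butyldimethylsilyl)oxy]-7-hydroxy-6-[(4-methoxybenzyl)oxy]nonadec-18-en-9-one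
Conditions: MgBr2·OEt2 (3 equiv), CH2Cl2, −78 → −30 °C; 1 M HCl work-up
Reagents that add atoms: none
Why: Mukaiyama aldol under Cram-chelate control, in which MgBr2 bridges the aldehyde and PMB-ether oxygens and the enol silane attacks the face opposite the pentyl group, forms the C7–C8 bond with the 6,7-syn (7S) carbinol.

**Step 12**
Reactants: 17 (6S,7S,10R)-10-[(tert-butyldimethylsilyl)oxy]-7-hydroxy-6-[(4-methoxybenzyl)oxy]nonadec-18-en-9-one
Product: 18 (6S,7S,9S,10R)-10-[(tert-butyldimethylsilyl)oxy]-6-[(4-methoxybenzyl)oxy]nonadec-18-ene-7,9-diol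
Conditions: Me4NBH(OAc)3, MeCN/AcOH (1:1), −30 °C
Reagents that add atoms: none
Why: Evans–Saksena reduction, where the C7 hydroxyl binds boron and delivers hydride intramolecularly through a chair transition state, gives the 1,3-anti diol and so (9S).

**Step 13**
Reactants: 18 (6S,7S,9S,10R)-10-[(tert-butyldimethylsilyl)oxy]-6-[(4-methoxybenzyl)oxy]nonadec-18-ene-7,9-diol
Product: 19 (2S,3R)-3-[(tert-butyldimethylsilyl)oxy]-1-[(2RS,4S,5S)-2-(4-methoxyphenyl)-5-pentyl-1,3-dioxolan-4-yl]dodec-11-en-2-ol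
Conditions: DDQ (1.2 equiv), 4 Å molecular sieves, dry CH2Cl2, −10 → 0 °C
Reagents that add atoms: none
Why: Oikawa–Yonemitsu oxidative acetalisation, in which DDQ oxidises the PMB ether to an oxocarbenium ion that the neighbouring C7 hydroxyl traps as a five-membered acetal, leaves the C9 hydroxyl as the only free one.

**Step 14**
Reactants: 19 (2S,3R)-3-[(tert-butyldimethylsilyl)oxy]-1-[(2RS,4S,5S)-2-(4-methoxyphenyl)-5-pentyl-1,3-dioxolan-4-yl]dodec-11-en-2-ol
Product: 20 (2S,3R)-3-[(tert-butyldimethylsilyl)oxy]-1-[(2RS,4S,5S)-2-(4-methoxyphenyl)-5-pentyl-1,3-dioxolan-4-yl]dodec-11-en-2-yl methanesulfonate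
Conditions: MsCl, Et3N, DMAP (cat.), CH2Cl2, 0 °C
Reagents that add atoms: methanesulfonyl chloride, CS(=O)(=O)Cl
Why: O-sulfonylation of the only free hydroxyl turns C9 into a leaving group with retention of configuration.

**Step 15**
Reactants: 20 (2S,3R)-3-[(tert-butyldimethylsilyl)oxy]-1-[(2RS,4S,5S)-2-(4-methoxyphenyl)-5-pentyl-1,3-dioxolan-4-yl]dodec-11-en-2-yl methanesulfonate
Product: 22 (2S,3S,5R)-5-[(1R)-1-[(tert-butyldimethylsilyl)oxy]dec-9-en-1-yl]-2-pentyloxolan-3-ol, via diol mesylate 21 (not isolated)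
Conditions: PPTS (30 mol%), MeOH, 40 °C; then K2CO3, rt
Reagents that add atoms: none
Why: Acetal methanolysis frees the 6,7-diol and base triggers a 5-exo-tet intramolecular Williamson etherification in which O6 displaces the C9 mesylate with inversion ((9S) to (9R)), giving the 2,3-cis-2,5-trans oxolane, while O7 could only form a strained oxetane and O10 is silylated.

**Step 16**
Reactants: 22 (2S,3S,5R)-5-[(1R)-1-[(tert-butyldimethylsilyl)oxy]dec-9-en-1-yl]-2-pentyloxolan-3-ol; 23 tetradecanoyl chloride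
Product: 24 (2S,3S,5R)-5-[(1R)-1-[(tert-butyldimethylsilyl)oxy]dec-9-en-1-yl]-2-pentyloxolan-3-yl tetradecanoate
Conditions: Et3N, DMAP (20 mol%), CH2Cl2, 0 °C → rt
Reagents that add atoms: none
Why: DMAP-catalysed esterification of the only free hydroxyl with the acid chloride proceeds with retention at C7.

**Step 17**
Reactants: 24 (2S,3S,5R)-5-[(1R)-1-[(tert-butyldimethylsilyl)oxy]dec-9-en-1-yl]-2-pentyloxolan-3-yl tetradecanoate
Product: 25 (2S,3S,5R)-5-[(1R)-1-hydroxydec-9-en-1-yl]-2-pentyloxolan-3-yl tetradecanoate (target)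
Conditions: HF·pyridine, pyridine/THF, 0 °C → rt
Reagents that add atoms: none
Why: Fluoride-mediated desilylation under buffered conditions removes the TBS ether without touching the ester, the terminal alkene or any stereocentre.

**Compound list**
1 | (S)-trityl glycidyl ether | C(OC[C@@H]1CO1)(c1ccccc1)(c1ccccc1)c1ccccc1 | starting material
2 | (2S)-1-(trityloxy)heptan-2-ol | CCCCC[C@H](O)COC(c1ccccc1)(c1ccccc1)c1ccccc1 | intermediate
3 | sodium (2S)-1-(trityloxy)heptan-2-olate | CCCCC[C@H]([O-])COC(c1ccccc1)(c1ccccc1)c1ccccc1.[Na+] | intermediate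
4 | (2S)-2-[(4-methoxybenzyl)oxy]-1-(trityloxy)heptane | CCCCC[C@H](OCc1ccc(OC)cc1)COC(c1ccccc1)(c1ccccc1)c1ccccc1 | intermediate
5 | (2S)-2-[(4-methoxybenzyl)oxy]heptan-1-ol | CCCCC[C@H](OCc1ccc(OC)cc1)CO | intermediate
6 | (2S)-2-[(4-methoxybenzyl)oxy]heptanal | CCCCC[C@H](OCc1ccc(OC)cc1)C=O | intermediate
7 | (4R)-4-benzyl-1,3-oxazolidin-2-one | O=C1N[C@H](Cc2ccccc2)CO1 | starting material
8 | undec-10-enoyl chloride | C=CCCCCCCCCC(=O)Cl | starting material
9 | (4R)-4-benzyl-3-(undec-10-enoyl)-1,3-oxazolidin-2-one | C=CCCCCCCCCC(=O)N1[C@H](Cc2ccccc2)COC1=O | intermediate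
10 | sodium Z-enolate of 9 | C=CCCCCCCC/C=C(\[O-])N1[C@H](Cc2ccccc2)COC1=O.[Na+] | intermediate
11 | (4R)-4-benzyl-3-[(2R)-2-hydroxyundec-10-enoyl]-1,3-oxazolidin-2-one | C=CCCCCCCC[C@@H](O)C(=O)N1[C@H](Cc2ccccc2)COC1=O | intermediate
12 | (2R)-2-hydroxy-N-methoxy-N-methylundec-10-enamide | C=CCCCCCCC[C@@H](O)C(=O)N(C)OC | intermediate
13 | (2R)-2-[(tert-butyldimethylsilyl)oxy]-N-methoxy-N-methylundec-10-enamide | C=CCCCCCCC[C@@H](O[Si](C)(C)C(C)(C)C)C(=O)N(C)OC | intermediate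
14 | (3R)-3-[(tert-butyldimethylsilyl)oxy]dodec-11-en-2-one | C=CCCCCCCC[C@@H](O[Si](C)(C)C(C)(C)C)C(C)=O | intermediate
15 | lithium (3R)-3-[(tert-butyldimethylsilyl)oxy]dodeca-1,11-dien-2-olate | C=CCCCCCCC[C@@H](O[Si](C)(C)C(C)(C)C)C(=C)[O-].[Li+] | intermediate
16 | (3R)-3-[(tert-butyldimethylsilyl)oxy]-2-[(trimethylsilyl)oxy]dodeca-1,11-diene | C=CCCCCCCC[C@@H](O[Si](C)(C)C(C)(C)C)C(=C)O[Si](C)(C)C | intermediate
17 | (6S,7S,10R)-10-[(tert-butyldimethylsilyl)oxy]-7-hydroxy-6-[(4-methoxybenzyl)oxy]nonadec-18-en-9-one | C=CCCCCCCC[C@@H](O[Si](C)(C)C(C)(C)C)C(=O)C[C@H](O)[C@@H](OCc1ccc(OC)cc1)CCCCC | intermediate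
18 | (6S,7S,9S,10R)-10-[(tert-butyldimethylsilyl)oxy]-6-[(4-methoxybenzyl)oxy]nonadec-18-ene-7,9-diol | C=CCCCCCCC[C@@H](O[Si](C)(C)C(C)(C)C)[C@@H](O)C[C@H](O)[C@@H](OCc1ccc(OC)cc1)CCCCC | intermediate
19 | (2S,3R)-3-[(tert-butyldimethylsilyl)oxy]-1-[(2RS,4S,5S)-2-(4-methoxyphenyl)-5-pentyl-1,3-dioxolan-4-yl]dodec-11-en-2-ol | C=CCCCCCCC[C@@H](O[Si](C)(C)C(C)(C)C)[C@@H](O)C[C@@H]1OC(c2ccc(OC)cc2)O[C@H]1CCCCC | intermediate
20 | C9 methanesulfonate of 19 | C=CCCCCCCC[C@@H](O[Si](C)(C)C(C)(C)C)[C@@H](OS(C)(=O)=O)C[C@@H]1OC(c2ccc(OC)cc2)O[C@H]1CCCCC | intermediate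
21 | (6S,7S,9S,10R)-10-[(tert-butyldimethylsilyl)oxy]-6,7-dihydroxynonadec-18-en-9-yl methanesulfonate | C=CCCCCCCC[C@@H](O[Si](C)(C)C(C)(C)C)[C@@H](OS(C)(=O)=O)C[C@H](O)[C@@H](O)CCCCC | intermediate
22 | (2S,3S,5R)-5-[(1R)-1-[(tert-butyldimethylsilyl)oxy]dec-9-en-1-yl]-2-pentyloxolan-3-ol | C=CCCCCCCC[C@@H](O[Si](C)(C)C(C)(C)C)[C@H]1C[C@H](O)[C@H](CCCCC)O1 | intermediate
23 | tetradecanoyl chloride | CCCCCCCCCCCCCC(=O)Cl | starting material
24 | (2S,3S,5R)-5-[(1R)-1-[(tert-butyldimethylsilyl)oxy]dec-9-en-1-yl]-2-pentyloxolan-3-yl tetradecanoate | C=CCCCCCCC[C@@H](O[Si](C)(C)C(C)(C)C)[C@H]1C[C@H](OC(=O)CCCCCCCCCCCCC)[C@H](CCCCC)O1 | intermediate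
25 | (2S,3S,5R)-5-[(1R)-1-hydroxydec-9-en-1-yl]-2-pentyloxolan-3-yl tetradecanoate | C=CCCCCCCC[C@@H](O)[C@H]1C[C@H](OC(=O)CCCCCCCCCCCCC)[C@H](CCCCC)O1 | target

**Totals**
Total step count: 17. Longest linear sequence: 13 steps (steps 5–17, from 7 and 8); the aldehyde branch (steps 1–4) joins at step 11.

**Three steps most likely to fail, with fallbacks**

Step 11 (chelate selectivity, PMB stability towards the Lewis acid, reactivity of a ketone enol silane). The fallback reverses the aldol polarity, so that the Felkin–Anh preference of an α-silyloxy aldehyde sets C9 and the directed reduction sets C7. It sets out from 6 and 13 and comes back at 18. Aldehyde 6 with MeMgBr (THF, −78 °C) gives (3S)-3-[(4-methoxybenzyl)oxy]octan-2-ol F1 as a carbinol epimer mixture. Dess–Martin periodinane oxidises this to (3S)-3-[(4-methoxybenzyl)oxy]octan-2-one F2, and LiN(iPr)2/Me3SiCl gives the kinetic enol silane (3S)-3-[(4-methoxybenzyl)oxy]-2-[(trimethylsilyl)oxy]oct-1-ene F3. Separately, 13 is reduced with iBu2AlH (THF, −78 °C) to (2R)-2-[(tert-butyldimethylsilyl)oxy]undec-10-enal F4. A BF3·OEt2-promoted Mukaiyama aldol of F3 with F4 (CH2Cl2, −78 °C, non-chelating, 9,10-anti) forms the C8–C9 bond and gives (6S,9S,10R)-10-[(tert-butyldimethylsilyl)oxy]-9-hydroxy-6-[(4-methoxybenzyl)oxy]nonadec-18-en-7-one F5. Me4NBH(OAc)3 reduction directed by the C9 hydroxyl (1,3-anti) then gives 18.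

Step 13 (over-oxidation to the anisate ester or incomplete acetal closure). The fallback masks O6/O7 as an acetonide after plain PMB removal. It sets out from 18 and comes back at 21. DDQ in wet CH2Cl2 (pH 7 buffer) gives (6S,7S,9S,10R)-10-[(tert-butyldimethylsilyl)oxy]nonadec-18-ene-6,7,9-triol F6. Equilibrating ketalisation (2,2-dimethoxypropane, PPTS) selects the trans-dioxolane of the threo 6,7-diol over the strained twist-boat 7,9-acetonide of the anti-1,3-diol, giving (2S,3R)-3-[(tert-butyldimethylsilyl)oxy]-1-[(4S,5S)-2,2-dimethyl-5-pentyl-1,3-dioxolan-4-yl]dodec-11-en-2-ol F7. MsCl/Et3N gives (2S,3R)-3-[(tert-butyldimethylsilyl)oxy]-1-[(4S,5S)-2,2-dimethyl-5-pentyl-1,3-dioxolan-4-yl]dodec-11-en-2-yl methanesulfonate F8, and PPTS/MeOH releases 21, which is cyclised with K2CO3 as in step 15.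

Step 15 (slow displacement or elimination at the hindered C9 mesylate next to the bulky silyl ether). The fallback closes the ring by reductive cycloetherification, which needs no leaving group. It sets out from 19 and comes back at 22. Dess–Martin oxidation of 19 gives (3R)-3-[(tert-butyldimethylsilyl)oxy]-1-[(2RS,4S,5S)-2-(4-methoxyphenyl)-5-pentyl-1,3-dioxolan-4-yl]dodec-11-en-2-one F9. 80% aqueous AcOH (rt) cleaves the acetal and the C6 hydroxyl closes onto the C9 ketone to give (2RS,4S,5S)-2-[(1R)-1-[(tert-butyldimethylsilyl)oxy]dec-9-en-1-yl]-5-pentyloxolane-2,4-diol F10. Et3SiH/BF3·OEt2 (CH2Cl2, −78 °C) reduces the derived five-membered oxocarbenium ion. By the Woerpel inside-attack model, hydride should enter cis to the pseudoaxial C7 oxygen, placing the C10 side chain trans to O7 and to the pentyl group, which is 22; this selectivity is a prediction and would need to be confirmed by NOE.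

**Further compounds**
F1 | step 11 | (3S)-3-[(4-methoxybenzyl)oxy]octan-2-ol (C2 epimers) | CCCCC[C@H](OCc1ccc(OC)cc1)C(C)O
F2 | step 11 | (3S)-3-[(4-methoxybenzyl)oxy]octan-2-one | CCCCC[C@H](OCc1ccc(OC)cc1)C(C)=O
F3 | step 11 | (3S)-3-[(4-methoxybenzyl)oxy]-2-[(trimethylsilyl)oxy]oct-1-ene | CCCCC[C@H](OCc1ccc(OC)cc1)C(=C)O[Si](C)(C)C
F4 | step 11 | (2R)-2-[(tert-butyldimethylsilyl)oxy]undec-10-enal | C=CCCCCCCC[C@@H](O[Si](C)(C)C(C)(C)C)C=O
F5 | step 11 | (6S,9S,10R)-10-[(tert-butyldimethylsilyl)oxy]-9-hydroxy-6-[(4-methoxybenzyl)oxy]nonadec-18-en-7-one | C=CCCCCCCC[C@@H](O[Si](C)(C)C(C)(C)C)[C@@H](O)CC(=O)[C@@H](OCc1ccc(OC)cc1)CCCCC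
F6 | step 13 | (6S,7S,9S,10R)-10-[(tert-butyldimethylsilyl)oxy]nonadec-18-ene-6,7,9-triol | C=CCCCCCCC[C@@H](O[Si](C)(C)C(C)(C)C)[C@@H](O)C[C@H](O)[C@@H](O)CCCCC
F7 | step 13 | (2S,3R)-3-[(tert-butyldimethylsilyl)oxy]-1-[(4S,5S)-2,2-dimethyl-5-pentyl-1,3-dioxolan-4-yl]dodec-11-en-2-ol | C=CCCCCCCC[C@@H](O[Si](C)(C)C(C)(C)C)[C@@H](O)C[C@@H]1OC(C)(C)O[C@H]1CCCCC
F8 | step 13 | (2S,3R)-3-[(tert-butyldimethylsilyl)oxy]-1-[(4S,5S)-2,2-dimethyl-5-pentyl-1,3-dioxolan-4-yl]dodec-11-en-2-yl methanesulfonate | C=CCCCCCCC[C@@H](O[Si](C)(C)C(C)(C)C)[C@@H](OS(C)(=O)=O)C[C@@H]1OC(C)(C)O[C@H]1CCCCC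
F9 | step 15 | (3R)-3-[(tert-butyldimethylsilyl)oxy]-1-[(2RS,4S,5S)-2-(4-methoxyphenyl)-5-pentyl-1,3-dioxolan-4-yl]dodec-11-en-2-one | C=CCCCCCCC[C@@H](O[Si](C)(C)C(C)(C)C)C(=O)C[C@@H]1OC(c2ccc(OC)cc2)O[C@H]1CCCCC
F10 | step 15 | (2RS,4S,5S)-2-[(1R)-1-[(tert-butyldimethylsilyl)oxy]dec-9-en-1-yl]-5-pentyloxolane-2,4-diol | C=CCCCCCCC[C@@H](O[Si](C)(C)C(C)(C)C)C1(O)C[C@H](O)[C@H](CCCCC)O1
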